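**Retrosynthetic overview**
1. The target is (3R)-8-hydroxy-3-(11-hydroxyundecyl)-6-methoxy-3,4-dihydroisocoumarin (ring A = benzene ring C4a–C8a; ring B = lactone C1/O2/C3/C4/C4a/C8a). The last operation only unmasks O8 (peri-selective O-demethylation) and the chain hydroxyl (silyl ether).
2. Key disconnection: ring B is taken apart in one move at C4–C4a, C1–C8a and O2–C1. This gives 1-iodo-2,4-dimethoxybenzene, carbon monoxide and an enantiopure terminal epoxide (C4/C3/O2 plus the chain). In the forward sense it is a three-component carbonylative Catellani annulation.
3. Enabling feature: C8a and C4a are neighbours in ring A, and C8a is flanked on its other side by oxygenated C8. An iodide on C8a therefore has one blocked ortho position (C8, which enforces norbornene extrusion) and exactly one free ortho C–H (C4a). C4–C3–O2 is a latent oxirane whose oxygen, once released, can reach an acyl group on C8a to close a six-membered ring.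
4. The epoxide is cut between chain carbons C1' and C2'. This gives (R)-epichlorohydrin (delivers C4, C3 with its configuration, O2 and C1') and the Grignard reagent of O-silylated 10-bromodecan-1-ol.
5. Ring order: ring A is bought. The oxirane is a temporary ring, closed in step 3 and opened in step 4. Ring B is the only ring of the target that is formed, in step 4.

Key step: step 4

Remark: the stereocentre in the target SMILES reads as (R) (O2 > C4 > C1' > H). The C–O bond at this carbon is never broken and the priority order O > CH2X > chain > H holds throughout, so the descriptor stays (R) from epichlorohydrin to the target.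

**Step 1**
Reactants: 1 10-bromodecan-1-ol
Product: 2 [(10-bromodecyl)oxy](tert-butyl)dimethylsilane
Conditions: TBSCl (1.1 equiv), imidazole (1.5 equiv), CH2Cl2, 0 °C to rt
Reagents that add atoms: tert-butyldimethylsilyl chloride (TBSCl), CC(C)(C)[Si](C)(C)Cl
Why: Imidazole-promoted silyl ether formation on a primary alcohol leaves the alkyl bromide untouched and masks the hydroxyl for the Grignard and acylpalladium stages.

**Step 2**
Reactants: 2 [(10-bromodecyl)oxy](tert-butyl)dimethylsilane; 3 (R)-epichlorohydrin
Product: 5 (2R)-13-(tert-butyldimethylsilyloxy)-1-chlorotridecan-2-ol, via Grignard reagent 4 (not isolated)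
Conditions: Mg turnings, THF, 40 °C; then CuI (10 mol%), 3, THF, −40 to 0 °C; aq. NH4Cl
Reagents that add atoms: none
Why: Copper-catalysed Grignard opening of a terminal epoxide proceeds by SN2 attack at the unsubstituted oxirane carbon faster than chloride displacement, so the C–O bond of the stereocentre is untouched and the (R) configuration of 3 is carried into 5.

**Step 3**
Reactants: 5 (2R)-13-(tert-butyldimethylsilyloxy)-1-chlorotridecan-2-ol
Product: 6 tert-butyldimethyl({11-[(2R)-oxiran-2-yl]undecyl}oxy)silane
Conditions: K2CO3 (2 equiv), MeOH, rt
Reagents that add atoms: none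
Why: Intramolecular Williamson etherification (3-exo-tet) of the chlorohydrin displaces the primary chloride, keeps the C–O bond at the stereocentre and therefore should give the (R)-oxirane, with the alkyl silyl ether stable to this mild base.

**Step 4**
Reactants: 6 tert-butyldimethyl({11-[(2R)-oxiran-2-yl]undecyl}oxy)silane; 7 1-iodo-2,4-dimethoxybenzene (1.5 equiv)
Product: 8 (3R)-3-[11-(tert-butyldimethylsilyloxy)undecyl]-6,8-dimethoxy-3,4-dihydro-1H-isochromen-1-one
Conditions: Pd(OAc)2 (10 mol%), XPhos (20 mol%), potassium 5-norbornene-2-carboxylate (50 mol%), K2CO3 (1.5 equiv), CO (1 atm, balloon), NMP, 80 °C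
Reagents that add atoms: carbon monoxide, [C-]#[O+]
Why: Proposed new method: zerovalent palladium inserts into the C–I bond of 7, carbopalladation of the norbornene mediator and base-assisted metalation of the only free ortho C–H give the aryl-norbornyl palladacycle, which opens oxirane 6 by SN2-type oxidative addition at its unsubstituted CH2 (tetravalent palladium), forms the aryl–CH2 bond by reductive elimination and expels the norbornene by β-carbon elimination, after which CO inserts into the regenerated aryl–palladium bond (aryl–C(=O) bond) and the alkoxide released from the oxirane captures the acylpalladium. The closest known reaction types are the Catellani reaction with epoxides as ortho-alkylating agents, terminated by a Heck reaction or by aryl–O bond formation, and the palladium-catalysed carbonylative lactonisation of 2-(2-iodoaryl)ethanols; only their merger, with CO as the ipso terminator, is new. Ring B is the one ring closed, by attack of the tethered alkoxide on the acylpalladium carbon (6-exo-trig acyl substitution, equivalent to C–O reductive elimination from a seven-membered acyl(alkoxo)palladacycle), while the strained oxirane is consumed. No stereocentre is created: only the CH2–O bond of the oxirane breaks, so the C–O bond at the stereocentre persists and (R)-6 maps onto (R)-C3. Site selectivity rests on the 2-methoxy group of 7, which blocks the second ortho position and supplies the ortho substituent that forces norbornene extrusion after a single alkylation, and regioselective opening rests on the steric bias of a monosubstituted oxirane. Chemoselectivity against early carbonylation is secured because no nucleophile able to drain an acylpalladium exists until the oxirane has been opened, so premature CO insertion stays reversible, low CO pressure and a high mediator loading keep norbornene insertion ahead, and after extrusion CO insertion into the crowded arylpalladium should outrun the slow aryl–O reductive elimination.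

**Step 5**
Reactants: 8 (3R)-3-[11-(tert-butyldimethylsilyloxy)undecyl]-6,8-dimethoxy-3,4-dihydro-1H-isochromen-1-one
Product: 10 (3R)-8-hydroxy-3-(11-hydroxyundecyl)-6-methoxy-3,4-dihydro-1H-isochromen-1-one, via aryloxydichloroborane 9 (not isolated)
Conditions: BCl3 (1 M in CH2Cl2, 3 equiv), CH2Cl2, −78 to 0 °C; then MeOH, 0 °C to rt
Reagents that add atoms: none
Why: In this chelation-controlled Lewis acid ether cleavage BCl3 is held between the lactone carbonyl O and the peri O8, so chloride dealkylates only the C8 methyl ether (the usual selectivity for aryl methyl ethers ortho to a carbonyl group) while the C6 ether, the lactone and C3 stay untouched, and methanolysis of the boron chelate in the same flask releases HCl that solvolyses the primary silyl ether (acid-catalysed desilylation), so any silyl ether already lost to BCl3 converges on the same product.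

**Compound list**
1 | 10-bromodecan-1-ol | OCCCCCCCCCCBr | starting material
2 | [(10-bromodecyl)oxy](tert-butyl)dimethylsilane | CC(C)(C)[Si](C)(C)OCCCCCCCCCCBr | intermediate
3 | (R)-epichlorohydrin, (2R)-2-(chloromethyl)oxirane | ClC[C@H]1CO1 | starting material
4 | 10-(tert-butyldimethylsilyloxy)decylmagnesium bromide | CC(C)(C)[Si](C)(C)OCCCCCCCCCC[Mg]Br | intermediate
5 | (2R)-13-(tert-butyldimethylsilyloxy)-1-chlorotridecan-2-ol | ClC[C@H](O)CCCCCCCCCCCO[Si](C)(C)C(C)(C)C | intermediate
6 | tert-butyldimethyl({11-[(2R)-oxiran-2-yl]undecyl}oxy)silane | C1[C@@H](CCCCCCCCCCCO[Si](C)(C)C(C)(C)C)O1 | intermediate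
7 | 1-iodo-2,4-dimethoxybenzene | COc1ccc(I)c(OC)c1 | starting material
8 | (3R)-3-[11-(tert-butyldimethylsilyloxy)undecyl]-6,8-dimethoxy-3,4-dihydro-1H-isochromen-1-one | COc1cc(OC)c2c(c1)C[C@@H](CCCCCCCCCCCO[Si](C)(C)C(C)(C)C)OC2=O | intermediate
9 | (3R)-3-[11-(tert-butyldimethylsilyloxy)undecyl]-8-(dichloroboryloxy)-6-methoxy-3,4-dihydro-1H-isochromen-1-one | COc1cc(OB(Cl)Cl)c2c(c1)C[C@@H](CCCCCCCCCCCO[Si](C)(C)C(C)(C)C)OC2=O | intermediate
10 | (3R)-8-hydroxy-3-(11-hydroxyundecyl)-6-methoxy-3,4-dihydro-1H-isochromen-1-one | COc1cc(O)c2c(c1)C[C@@H](CCCCCCCCCCCO)OC2=O | target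

**Total step count:** 5. **Longest linear sequence:** 5 steps (1 → 2 → 5 → 6 → 8 → 10).

**Steps most likely to fail**

**Step 4 (key step).**
- What may go wrong:
  - CO may bind zerovalent palladium too strongly.
  - CO may insert into the aryl- or norbornylpalladium species before the palladacycle has formed.
  - The alkoxide may close directly onto the aryl carbon before CO uptake.
- The fallback sets out from 6, returns at 8, and spreads the bond formations over three known reactions.
  - Commercial 3,5-dimethoxyphenylmagnesium chloride opens 6 at its CH2 terminus under CuI catalysis (THF, −30 °C). This should give (2R)-13-(tert-butyldimethylsilyloxy)-1-(3,5-dimethoxyphenyl)tridecan-2-ol F1.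
  - Electrophilic iodination with N-iodosuccinimide (MeCN, 0 °C) should go to the ring position ortho to the side chain and para to a methoxy group. This gives (2R)-13-(tert-butyldimethylsilyloxy)-1-(2-iodo-3,5-dimethoxyphenyl)tridecan-2-ol F2.
  - Intramolecular alkoxycarbonylation (PdCl2(PPh3)2, CO 1 atm, K2CO3, DMF, 80 °C) then closes ring B to give 8.

**Step 2.**
- What may go wrong:
  - Wurtz-type homocoupling may occur during Grignard formation.
  - Magnesium halide may open the oxirane.
  - Halide-mediated epoxide scrambling may erode the enantiopurity.
- The fallback sets out from 2, returns at 6, and sets the stereocentre by kinetic resolution instead of from the chiral pool.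
  - 2 is coupled with commercial allylmagnesium bromide (Li2CuCl4 cat., THF, 0 °C) to tert-butyldimethyl(tridec-12-en-1-yloxy)silane F3.
  - F3 is epoxidised with mCPBA (NaHCO3, CH2Cl2, 0 °C) to racemic tert-butyldimethyl{[11-(oxiran-2-yl)undecyl]oxy}silane F4.
  - Hydrolytic kinetic resolution follows, with (R,R)-(salen)Co(OAc) (0.5 mol%; salen = N,N'-bis(3,5-di-tert-butylsalicylidene)-1,2-cyclohexanediamine dianion) and H2O (0.55 equiv). It should hydrolyse the (S)-enantiomer and leave (R)-epoxide 6.

**Step 5.**
- What may go wrong:
  - The reagent may discriminate poorly between the two aryl methyl ethers.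
  - The silyl ether may be removed incompletely.
- The fallback sets out from 8, returns at 10, and replaces selective cleavage by exhaustive cleavage followed by selective re-alkylation.
  - BBr3 (excess, CH2Cl2, −78 to 0 °C, aqueous work-up) should remove both methyl groups and the silyl group. This gives (3R)-6,8-dihydroxy-3-(11-hydroxyundecyl)-3,4-dihydro-1H-isochromen-1-one F5.
  - MeI (1.0 equiv) with K2CO3 in acetone at rt should alkylate only O6. O8–H is locked in a hydrogen bond to the lactone carbonyl, and the aliphatic hydroxyl is not deprotonated. This gives 10.

**Further compounds**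
F1 | step 4 | (2R)-13-(tert-butyldimethylsilyloxy)-1-(3,5-dimethoxyphenyl)tridecan-2-ol | COc1cc(OC)cc(c1)C[C@@H](CCCCCCCCCCCO[Si](C)(C)C(C)(C)C)O
F2 | step 4 | (2R)-13-(tert-butyldimethylsilyloxy)-1-(2-iodo-3,5-dimethoxyphenyl)tridecan-2-ol | COc1cc(OC)c(I)c(c1)C[C@@H](CCCCCCCCCCCO[Si](C)(C)C(C)(C)C)O
F3 | step 2 | tert-butyldimethyl(tridec-12-en-1-yloxy)silane | C=CCCCCCCCCCCCO[Si](C)(C)C(C)(C)C
F4 | step 2 | racemic tert-butyldimethyl{[11-(oxiran-2-yl)undecyl]oxy}silane | C1C(CCCCCCCCCCCO[Si](C)(C)C(C)(C)C)O1
F5 | step 5 | (3R)-6,8-dihydroxy-3-(11-hydroxyundecyl)-3,4-dihydro-1H-isochromen-1-one | Oc1cc(O)c2c(c1)C[C@@H](CCCCCCCCCCCO)OC2=O
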